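**Retrosynthetic overview**

- Elemane numbering is used: C10 (quaternary; C14 methyl, C1=C2 vinyl), C9, C8 (acyloxy), C7, C6 (lactone O), C5 (carrying C4(=C3)–C15) and lactone carbons C11–C13. The route rests on the γ-lactone fused at C6–C7 of the cyclohexane: C6, taken back to a ketone, and the C12 carbonyl are 1,4-related through the C7–C11 bond, the pattern a donor–acceptor cyclopropane over C6, C7 and C11 releases.
- α-Methylene lactone ⇒ γ-keto ester ⇒ siloxycyclopropane ester ⇒ C6=C7 silyl enol ether of an 8α-silyloxy cyclohexanone + ethyl diazoacetate (forms C7–C11 and C6–C11).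
- Cyclohexanone ⇒ intramolecular aldol (C7–C8) of a C6 methyl ketone onto a C8 aldehyde; C5–C10 and both stereocentres ⇒ enantioselective Ireland–Claisen rearrangement of an (E)-allyl but-3-enoate made from 4-methyl itaconate and a butynyl silyl ether.
- Ring order: cyclohexane (aldol), cyclopropane (carbenoid, reopened), γ-lactone (C6 reduction and lactonisation); the C8 ester with the (Z)-acid and desilylation come last.

Key step: step 13

Assumption: the (R,R) enantiomer of the diazaborolidine bromide is taken to be the one that delivers the (2R,3S) Claisen acid; should the sense of induction prove opposite, its (S,S) antipode is used with no other change.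

Abbreviations: TBS = tert-butyldimethylsilyl, TBDPS = tert-butyldiphenylsilyl, TMS = trimethylsilyl; α/β refer to the ring face opposite to/same as the C10 methyl.

**Route**

Step 1
Reactants: 1 4-methyl hydrogen itaconate
Product: 2 methyl 3-(hydroxymethyl)but-3-enoate
Conditions: BH3·SMe2 (1.1 equiv), THF, −10 to 0 °C; MeOH
Reagents that add atoms: none
Why: Borane reduces the free carboxylic acid through its acyloxyborane much faster than the ester or the electron-poor 1,1-disubstituted alkene (chemoselective acid reduction), and the crude alcohol is silylated at once so that it cannot lactonise.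

Step 2
Reactants: 2 methyl 3-(hydroxymethyl)but-3-enoate
Product: 3 methyl 3-(TBDPS-oxymethyl)but-3-enoate
Conditions: TBDPSCl, imidazole, DMF, 0 °C to rt
Reagents that add atoms: tert-butyl(chloro)diphenylsilane, CC(C)(C)[Si](Cl)(c1ccccc1)c1ccccc1
Why: Standard silylation of a primary allylic alcohol; a bulky silyl ether is chosen because, unlike a benzyl or allyl ether, it should not engage the later carbenoid in oxonium ylide chemistry and it outlasts the C8 silyl ether.

Step 3
Reactants: 3 methyl 3-(TBDPS-oxymethyl)but-3-enoate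
Product: 4 3-(TBDPS-oxymethyl)but-3-enoic acid
Conditions: LiOH, THF–H2O, 0 °C; then cold 1 M HCl
Reagents that add atoms: lithium hydroxide, [Li+].[OH-]
Why: Saponification at 0 °C should hydrolyse the methyl ester without moving the β,γ-double bond into conjugation.

Step 4
Reactants: 5 4-(TBS-oxy)but-1-yne
Product: 7 (E)-5-(TBS-oxy)-3-methylpent-2-en-1-ol, via alkenylalane 6 (not isolated)
Conditions: Me3Al, Cp2ZrCl2 (0.25 equiv), CH2Cl2, 0 °C to rt; then n-BuLi, THF, −78 °C; (CH2O)n, −78 °C to rt; aq Rochelle salt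
Reagents that add atoms: trimethylaluminium, C[Al](C)C; formaldehyde (from paraformaldehyde), C=O
Why: Negishi zirconium-catalysed carboalumination adds methyl and aluminium syn across the terminal alkyne with methyl on the internal carbon, and the derived alanate traps formaldehyde with retention, which fixes the (E) geometry that the Claisen chair later turns into the C10 configuration.

Step 5
Reactants: 4 3-(TBDPS-oxymethyl)but-3-enoic acid; 7 (E)-5-(TBS-oxy)-3-methylpent-2-en-1-ol
Product: 8 (E)-5-(TBS-oxy)-3-methylpent-2-en-1-yl 3-(TBDPS-oxymethyl)but-3-enoate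
Conditions: PPh3, DIAD, THF, 0 °C to rt
Reagents that add atoms: none
Why: Mitsunobu esterification activates the primary allylic alcohol and not the acid, so the β,γ-unsaturated acid never becomes an acylating species that could slip into conjugation, and displacement at the primary carbinol is direct.

Step 6
Reactants: 8 (E)-5-(TBS-oxy)-3-methylpent-2-en-1-yl 3-(TBDPS-oxymethyl)but-3-enoate
Product: 10 (2R,3S)-3-[2-(TBS-oxy)ethyl]-3-methyl-2-[3-(TBDPS-oxy)prop-1-en-2-yl]pent-4-enoic acid, via boron ketene acetal 9 (not isolated)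
Conditions: (R,R)-2-bromo-4,5-diphenyl-1,3-bis[3,5-bis(trifluoromethyl)phenylsulfonyl]-1,3,2-diazaborolidine (generated in the flask from the (R,R)-bis-sulfonamide and BBr3 in CH2Cl2, volatiles removed), Et3N, toluene–hexane, −78 °C, then 4 °C to rt; aq work-up
Reagents that add atoms: none
Why: Enantioselective Ireland–Claisen rearrangement in which soft enolisation by the bromoborane and Et3N gives the boron ketene acetal with the C4 substituent trans to the bulky O–B group, the chair transition state with the C9 chain of the (E)-alkene equatorial sets the C5/C10 relative configuration, and the C2-symmetric sulfonamide ligand shields one enolate face to set the absolute sense.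

Step 7
Reactants: 10 (2R,3S)-3-[2-(TBS-oxy)ethyl]-3-methyl-2-[3-(TBDPS-oxy)prop-1-en-2-yl]pent-4-enoic acid
Product: 12 (3R,4S)-4-[2-(TBS-oxy)ethyl]-4-methyl-3-[3-(TBDPS-oxy)prop-1-en-2-yl]hex-5-en-2-one, via dilithium gem-diolate 11 (not isolated)
Conditions: MeLi (4 equiv), Et2O, 0 °C to rt; then cold dilute HCl
Reagents that add atoms: methyllithium, [Li]C
Why: Addition of MeLi to the lithium carboxylate stops at the dilithium gem-diolate, which releases the methyl ketone only on work-up (carboxylic acid to methyl ketone), so no enolisable ketone is exposed to base and C5 should keep its configuration.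

Step 8
Reactants: 12 (3R,4S)-4-[2-(TBS-oxy)ethyl]-4-methyl-3-[3-(TBDPS-oxy)prop-1-en-2-yl]hex-5-en-2-one
Product: 13 (3R,4S)-4-(2-hydroxyethyl)-4-methyl-3-[3-(TBDPS-oxy)prop-1-en-2-yl]hex-5-en-2-one
Conditions: AcOH–THF–H2O (3:1:1), rt
Reagents that add atoms: none
Why: Mild aqueous acid cleaves the unhindered primary TBS ether while the far more acid-stable TBDPS ether stays (selective desilylation).

Step 9
Reactants: 13 (3R,4S)-4-(2-hydroxyethyl)-4-methyl-3-[3-(TBDPS-oxy)prop-1-en-2-yl]hex-5-en-2-one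
Product: 14 (3S,4R)-3-ethenyl-3-methyl-5-oxo-4-[3-(TBDPS-oxy)prop-1-en-2-yl]hexanal
Conditions: Dess–Martin periodinane, NaHCO3, CH2Cl2, 0 °C to rt
Reagents that add atoms: none
Why: Buffered periodinane oxidation converts the primary alcohol (drawn from its lactol equilibrium) into the aldehyde under neutral conditions that should leave the β,γ-unsaturated ketone and its α-stereocentre alone.

Step 10
Reactants: 14 (3S,4R)-3-ethenyl-3-methyl-5-oxo-4-[3-(TBDPS-oxy)prop-1-en-2-yl]hexanal
Product: 15 (2R,3S,5S)-3-ethenyl-5-hydroxy-3-methyl-2-[3-(TBDPS-oxy)prop-1-en-2-yl]cyclohexan-1-one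
Conditions: proline (0.3 equiv, using the enantiomer matched to 14), DMSO, rt, dilute
Reagents that add atoms: none
Why: Amine-catalysed intramolecular aldol (6-enolendo) in which only the enamine on the methyl side can reach the aldehyde, and the new C8 stereocentre is set by the substrate because in the chair with the C5 side chain equatorial an axial C8 oxygen would be 1,3-diaxial to the C10 methyl, so the hydroxyl should come out equatorial (8α), which is also the thermodynamic ketol.

Step 11
Reactants: 15 (2R,3S,5S)-3-ethenyl-5-hydroxy-3-methyl-2-[3-(TBDPS-oxy)prop-1-en-2-yl]cyclohexan-1-one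
Product: 16 (2R,3S,5S)-5-(TBS-oxy)-3-ethenyl-3-methyl-2-[3-(TBDPS-oxy)prop-1-en-2-yl]cyclohexan-1-one
Conditions: TBSOTf, 2,6-lutidine, CH2Cl2, −78 °C
Reagents that add atoms: tert-butyldimethylsilyl trifluoromethanesulfonate, CC(C)(C)[Si](C)(C)OS(=O)(=O)C(F)(F)F
Why: Silyl triflate with a hindered pyridine base silylates the secondary alcohol at low temperature faster than the β-hydroxy ketone can dehydrate or enolise.

Step 12
Reactants: 16 (2R,3S,5S)-5-(TBS-oxy)-3-ethenyl-3-methyl-2-[3-(TBDPS-oxy)prop-1-en-2-yl]cyclohexan-1-one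
Product: 18 (3S,5S,6R)-3-(TBS-oxy)-5-ethenyl-5-methyl-6-[3-(TBDPS-oxy)prop-1-en-2-yl]-1-(TMS-oxy)cyclohex-1-ene, via lithium enolate 17 (not isolated)
Conditions: LiN(i-Pr)2 added to 16 and TMSCl, THF, −78 °C; Et3N, pentane, filtration; used crude
Reagents that add atoms: chlorotrimethylsilane, C[Si](C)(C)Cl
Why: Kinetic deprotonation takes a proton from the unhindered C7 methylene and not from the neopentylic C5 methine, and silylation of the enolate in the same flask at −78 °C should outrun β-elimination of the C8 silyloxy group (kinetic silyl enol ether formation).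

Step 13
Reactants: 18 (3S,5S,6R)-3-(TBS-oxy)-5-ethenyl-5-methyl-6-[3-(TBDPS-oxy)prop-1-en-2-yl]-1-(TMS-oxy)cyclohex-1-ene; 19 ethyl diazoacetate
Product: 20 ethyl 2-(TBS-oxy)-4-ethenyl-4-methyl-5-[3-(TBDPS-oxy)prop-1-en-2-yl]-6-(TMS-oxy)bicyclo[4.1.0]heptane-7-carboxylate (cyclopropane on the β face, ester exo)
Conditions: Rh2(OAc)4 (1 mol %), CH2Cl2, rt, slow addition of 19
Reagents that add atoms: none
Why: Rh2(OAc)4 decomposes 19 with loss of N2 to an electrophilic rhodium carbenoid that adds to the C6=C7 enol ether in a concerted, asynchronous [2+1] step, C7–C11 forming first at the nucleophilic enol ether terminus and C6–C11 following as the carbenoid carbon collapses onto the developing oxocarbenium centre. This is the established cyclopropanation of silyl enol ethers with diazoacetates to 2-siloxycyclopropanecarboxylates. The three-membered ring is closed by carbene transfer, both new bonds coming from the one carbon and C6–C11 being the ring-closing bond, which gives the cis-fused bicyclo[4.1.0]heptane. C7, and with it the cis-related C6, should be set by attack anti to the neighbouring C8 OTBS group, which flanks the carbon where bonding is most advanced, whereas the axial C10 methyl is 1,3 only to C6 where bonding lags; C11 is expected mainly exo for steric reasons and, like C6, is erased in the next step. The step needs chemoselectivity for the enol ether over the C1=C2 vinyl and C3=C4 methylene groups and β-facial selectivity; the first is secured by the much greater nucleophilicity of the silyl enol ether (the vinyl group is neopentylic and monosubstituted, the methylene group carries an inductively deactivating allylic silyloxy group) and the second by the bulky C8 silyl ether, while silyl in place of alkyl ethers keeps oxonium ylide chemistry out.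

Step 14
Reactants: 20 ethyl 2-(TBS-oxy)-4-ethenyl-4-methyl-5-[3-(TBDPS-oxy)prop-1-en-2-yl]-6-(TMS-oxy)bicyclo[4.1.0]heptane-7-carboxylate
Product: 21 ethyl 2-[(1R,3R,4S,6S)-6-(TBS-oxy)-4-ethenyl-4-methyl-2-oxo-3-[3-(TBDPS-oxy)prop-1-en-2-yl]cyclohexyl]acetate
Conditions: Et3N·3HF, THF, 0 °C to rt
Reagents that add atoms: none
Why: Fluoride removes the TMS group and the cyclopropanolate opens at the donor–acceptor C6–C11 bond to the ester-stabilised carbanion, which is protonated (ring opening of a 2-siloxycyclopropanecarboxylate to a γ-oxo ester); C7–C11 is untouched and the acetate arm sits equatorial, the stable arrangement α to the new ketone.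

Step 15
Reactants: 21 ethyl 2-[(1R,3R,4S,6S)-6-(TBS-oxy)-4-ethenyl-4-methyl-2-oxo-3-[3-(TBDPS-oxy)prop-1-en-2-yl]cyclohexyl]acetate
Product: 23 8α-(TBS-oxy)-15-(TBDPS-oxy)elema-1,3-dien-6α,12-olide (trans-fused γ-lactone), via hydroxy ester 22 (not isolated)
Conditions: SmI2 (2.5 equiv), H2O, THF, 0 °C; then p-TsOH (catalytic), toluene, rt
Reagents that add atoms: none
Why: Electron-transfer reduction by SmI2 passes through a ketyl and an α-oxido organosamarium that should be protonated to the thermodynamically preferred equatorial 6α-carbinol, the outcome of dissolving-metal-type reductions of cyclohexanones with a syn-axial methyl for which hydride reagents give the axial alcohol, and the 6α-hydroxyl then closes the trans-fused γ-lactone with the equatorial C7 acetate arm under acid catalysis.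

Step 16
Reactants: 23 8α-(TBS-oxy)-15-(TBDPS-oxy)elema-1,3-dien-6α,12-olide
Product: 25 13-(dimethylamino)-8α-(TBS-oxy)-15-(TBDPS-oxy)elema-1,3-dien-6α,12-olide (C11 epimers), via lithium enolate 24 (not isolated)
Conditions: LiN(i-Pr)2, THF, −78 °C; then Me2N=CH2+ I−, −78 to 0 °C
Reagents that add atoms: dimethylmethyleneammonium iodide, C=[N+](C)C.[I-]
Why: The lactone can only be enolised at C11, and the enolate is aminomethylated by the iminium salt (Mannich reaction); the C11 configuration does not matter because it is lost in the next step.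

Step 17
Reactants: 25 13-(dimethylamino)-8α-(TBS-oxy)-15-(TBDPS-oxy)elema-1,3-dien-6α,12-olide
Product: 27 8α-(TBS-oxy)-15-(TBDPS-oxy)elema-1,3,11(13)-trien-6α,12-olide, via trimethylammonium iodide 26 (not isolated)
Conditions: MeI, MeOH, rt; then aq NaHCO3, EtOAc, rt
Reagents that add atoms: none
Why: Quaternisation of the amine followed by mild-base elimination of trimethylamine from the β-ammonio lactone (Hofmann-type elimination) gives the exocyclic C11=C13 methylene without exposing the product to a strong nucleophile.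

Step 18
Reactants: 27 8α-(TBS-oxy)-15-(TBDPS-oxy)elema-1,3,11(13)-trien-6α,12-olide
Product: 28 8α-hydroxy-15-(TBDPS-oxy)elema-1,3,11(13)-trien-6α,12-olide
Conditions: HF (48 % aq), MeCN, 0 °C
Reagents that add atoms: none
Why: Aqueous HF in acetonitrile cleaves the secondary TBS ether much faster than the primary TBDPS ether, and the acidic medium should leave the Michael-acceptor lactone untouched (selective desilylation).

Step 19
Reactants: 29 (E)-crotonaldehyde
Product: 30 (Z)-2-iodobut-2-enal
Conditions: I2, K2CO3, DMAP (catalytic), THF–H2O, rt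
Reagents that add atoms: iodine, II
Why: Amine-catalysed α-iodination of the enal (conjugate addition of DMAP, iodination of the enolate, elimination) gives the thermodynamically preferred isomer with iodine cis to the methyl group.

Step 20
Reactants: 30 (Z)-2-iodobut-2-enal
Product: 31 (Z)-2-iodobut-2-en-1-ol
Conditions: NaBH4, MeOH, 0 °C
Reagents that add atoms: none
Why: 1,2-Reduction of the aldehyde by borohydride leaves the vinyl iodide and its geometry intact.

Step 21
Reactants: 31 (Z)-2-iodobut-2-en-1-ol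
Product: 32 (Z)-1-(TBS-oxy)-2-iodobut-2-ene
Conditions: TBSCl, imidazole, CH2Cl2, rt
Reagents that add atoms: tert-butyl(chloro)dimethylsilane, CC(C)(C)[Si](C)(C)Cl
Why: Standard silylation masks the hydroxyl before lithiation and later acylation.

Step 22
Reactants: 32 (Z)-1-(TBS-oxy)-2-iodobut-2-ene
Product: 34 (Z)-2-(TBS-oxymethyl)but-2-enoic acid, via vinyllithium 33 (not isolated)
Conditions: t-BuLi (2.1 equiv), Et2O, −78 °C; then CO2; cold dilute HCl
Reagents that add atoms: carbon dioxide, O=C=O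
Why: Iodine–lithium exchange at −78 °C gives a configurationally stable vinyllithium that is carboxylated with retention, so the carboxyl group ends cis to the methyl group, which is the (Z) acid of the side chain.

Step 23
Reactants: 34 (Z)-2-(TBS-oxymethyl)but-2-enoic acid; 28 8α-hydroxy-15-(TBDPS-oxy)elema-1,3,11(13)-trien-6α,12-olide
Product: 36 8α-[(Z)-2-(TBS-oxymethyl)but-2-enoyloxy]-15-(TBDPS-oxy)elema-1,3,11(13)-trien-6α,12-olide, via mixed anhydride 35 (not isolated)
Conditions: 2,4,6-Cl3C6H2COCl, Et3N, toluene, rt; then 28, DMAP, toluene, rt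
Reagents that add atoms: none
Why: Yamaguchi esterification through the mixed anhydride and DMAP acylates the hindered equatorial C8 alcohol at room temperature, conditions under which angelate-type (Z) acids keep their geometry.

Step 24
Reactants: 36 8α-[(Z)-2-(TBS-oxymethyl)but-2-enoyloxy]-15-(TBDPS-oxy)elema-1,3,11(13)-trien-6α,12-olide
Product: 37 CNP0111202.1, 8α-[(Z)-2-(hydroxymethyl)but-2-enoyloxy]-15-hydroxyelema-1,3,11(13)-trien-6α,12-olide
Conditions: HF·pyridine, pyridine, THF, 0 °C to rt
Reagents that add atoms: none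
Why: Buffered fluoride cleaves both primary silyl ethers (global desilylation) under mildly acidic conditions that should spare the α-methylene lactone and the (Z) ester.

**Compound list**

1 | 4-methyl hydrogen itaconate | C=C(CC(=O)OC)C(=O)O | starting material
2 | methyl 3-(hydroxymethyl)but-3-enoate | C=C(CO)CC(=O)OC | intermediate
3 | methyl 3-(TBDPS-oxymethyl)but-3-enoate | C=C(CO[Si](c1ccccc1)(c1ccccc1)C(C)(C)C)CC(=O)OC | intermediate
4 | 3-(TBDPS-oxymethyl)but-3-enoic acid | C=C(CO[Si](c1ccccc1)(c1ccccc1)C(C)(C)C)CC(=O)O | intermediate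
5 | 4-(TBS-oxy)but-1-yne | C#CCCO[Si](C)(C)C(C)(C)C | starting material
6 | dimethyl[(E)-4-(TBS-oxy)-2-methylbut-1-en-1-yl]alane | C[Al](C)/C=C(\C)CCO[Si](C)(C)C(C)(C)C | intermediate
7 | (E)-5-(TBS-oxy)-3-methylpent-2-en-1-ol | OC/C=C(\C)CCO[Si](C)(C)C(C)(C)C | intermediate
8 | (E)-5-(TBS-oxy)-3-methylpent-2-en-1-yl 3-(TBDPS-oxymethyl)but-3-enoate | C=C(CO[Si](c1ccccc1)(c1ccccc1)C(C)(C)C)CC(=O)OC/C=C(\C)CCO[Si](C)(C)C(C)(C)C | intermediate
9 | boron ketene acetal of 8 (C4 substituent trans to O–B; boron in the (R,R)-bis-sulfonyl diazaborolidine) | C=C(CO[Si](c1ccccc1)(c1ccccc1)C(C)(C)C)/C=C(/OB1N(S(=O)(=O)c2cc(C(F)(F)F)cc(C(F)(F)F)c2)[C@H](c2ccccc2)[C@@H](c2ccccc2)N1S(=O)(=O)c1cc(C(F)(F)F)cc(C(F)(F)F)c1)OC/C=C(\C)CCO[Si](C)(C)C(C)(C)C | intermediate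
10 | (2R,3S)-3-[2-(TBS-oxy)ethyl]-3-methyl-2-[3-(TBDPS-oxy)prop-1-en-2-yl]pent-4-enoic acid | C=C[C@](C)(CCO[Si](C)(C)C(C)(C)C)[C@@H](C(=O)O)C(=C)CO[Si](c1ccccc1)(c1ccccc1)C(C)(C)C | intermediate
11 | dilithium gem-diolate formed from 10 and MeLi | [Li+].[Li+].C=C[C@](C)(CCO[Si](C)(C)C(C)(C)C)[C@@H](C(C)([O-])[O-])C(=C)CO[Si](c1ccccc1)(c1ccccc1)C(C)(C)C | intermediate
12 | (3R,4S)-4-[2-(TBS-oxy)ethyl]-4-methyl-3-[3-(TBDPS-oxy)prop-1-en-2-yl]hex-5-en-2-one | C=C[C@](C)(CCO[Si](C)(C)C(C)(C)C)[C@@H](C(C)=O)C(=C)CO[Si](c1ccccc1)(c1ccccc1)C(C)(C)C | intermediate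
13 | (3R,4S)-4-(2-hydroxyethyl)-4-methyl-3-[3-(TBDPS-oxy)prop-1-en-2-yl]hex-5-en-2-one | C=C[C@](C)(CCO)[C@@H](C(C)=O)C(=C)CO[Si](c1ccccc1)(c1ccccc1)C(C)(C)C | intermediate
14 | (3S,4R)-3-ethenyl-3-methyl-5-oxo-4-[3-(TBDPS-oxy)prop-1-en-2-yl]hexanal | C=C[C@](C)(CC=O)[C@@H](C(C)=O)C(=C)CO[Si](c1ccccc1)(c1ccccc1)C(C)(C)C | intermediate
15 | (2R,3S,5S)-3-ethenyl-5-hydroxy-3-methyl-2-[3-(TBDPS-oxy)prop-1-en-2-yl]cyclohexan-1-one (8α-hydroxy C6 ketone) | C=C[C@]1(C)C[C@H](O)CC(=O)[C@H]1C(=C)CO[Si](c1ccccc1)(c1ccccc1)C(C)(C)C | intermediate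
16 | (2R,3S,5S)-5-(TBS-oxy)-3-ethenyl-3-methyl-2-[3-(TBDPS-oxy)prop-1-en-2-yl]cyclohexan-1-one | C=C[C@]1(C)C[C@H](O[Si](C)(C)C(C)(C)C)CC(=O)[C@H]1C(=C)CO[Si](c1ccccc1)(c1ccccc1)C(C)(C)C | intermediate
17 | lithium C6=C7 enolate of 16 | [Li+].C=C[C@]1(C)C[C@H](O[Si](C)(C)C(C)(C)C)C=C([O-])[C@H]1C(=C)CO[Si](c1ccccc1)(c1ccccc1)C(C)(C)C | intermediate
18 | (3S,5S,6R)-3-(TBS-oxy)-5-ethenyl-5-methyl-6-[3-(TBDPS-oxy)prop-1-en-2-yl]-1-(TMS-oxy)cyclohex-1-ene (C6=C7 silyl enol ether) | C=C[C@]1(C)C[C@H](O[Si](C)(C)C(C)(C)C)C=C(O[Si](C)(C)C)[C@H]1C(=C)CO[Si](c1ccccc1)(c1ccccc1)C(C)(C)C | intermediate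
19 | ethyl diazoacetate | CCOC(=O)C=[N+]=[N-] | starting material
20 | ethyl 2-(TBS-oxy)-4-ethenyl-4-methyl-5-[3-(TBDPS-oxy)prop-1-en-2-yl]-6-(TMS-oxy)bicyclo[4.1.0]heptane-7-carboxylate (cyclopropane fused at C6–C7 on the β face, cis to the C5 side chain and trans to C8–OTBS; C6 OTMS α; ester exo) | C=C[C@]1(C)C[C@H](O[Si](C)(C)C(C)(C)C)[C@H]2[C@H](C(=O)OCC)[C@@]2(O[Si](C)(C)C)[C@H]1C(=C)CO[Si](c1ccccc1)(c1ccccc1)C(C)(C)C | intermediate
21 | ethyl 2-[(1R,3R,4S,6S)-6-(TBS-oxy)-4-ethenyl-4-methyl-2-oxo-3-[3-(TBDPS-oxy)prop-1-en-2-yl]cyclohexyl]acetate | C=C[C@]1(C)C[C@H](O[Si](C)(C)C(C)(C)C)[C@@H](CC(=O)OCC)C(=O)[C@H]1C(=C)CO[Si](c1ccccc1)(c1ccccc1)C(C)(C)C | intermediate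
22 | 6α-hydroxy ester (ethyl ester of the seco acid of 23; C6 OH equatorial, trans to the C7 arm) | C=C[C@]1(C)C[C@H](O[Si](C)(C)C(C)(C)C)[C@@H](CC(=O)OCC)[C@H](O)[C@H]1C(=C)CO[Si](c1ccccc1)(c1ccccc1)C(C)(C)C | intermediate
23 | 8α-(TBS-oxy)-15-(TBDPS-oxy)elema-1,3-dien-6α,12-olide (5α-H, 7α-H, 10β-methyl; trans-fused lactone) | C=C[C@]1(C)C[C@H](O[Si](C)(C)C(C)(C)C)[C@H]2CC(=O)O[C@@H]2[C@H]1C(=C)CO[Si](c1ccccc1)(c1ccccc1)C(C)(C)C | intermediate
24 | lithium enolate of lactone 23 | [Li+].C=C[C@]1(C)C[C@H](O[Si](C)(C)C(C)(C)C)[C@H]2C=C([O-])O[C@@H]2[C@H]1C(=C)CO[Si](c1ccccc1)(c1ccccc1)C(C)(C)C | intermediate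
25 | 13-(dimethylamino)-8α-(TBS-oxy)-15-(TBDPS-oxy)elema-1,3-dien-6α,12-olide (C11 configuration not controlled) | C=C[C@]1(C)C[C@H](O[Si](C)(C)C(C)(C)C)[C@H]2C(CN(C)C)C(=O)O[C@@H]2[C@H]1C(=C)CO[Si](c1ccccc1)(c1ccccc1)C(C)(C)C | intermediate
26 | trimethylammonium iodide of 25 | [I-].C=C[C@]1(C)C[C@H](O[Si](C)(C)C(C)(C)C)[C@H]2C(C[N+](C)(C)C)C(=O)O[C@@H]2[C@H]1C(=C)CO[Si](c1ccccc1)(c1ccccc1)C(C)(C)C | intermediate
27 | 8α-(TBS-oxy)-15-(TBDPS-oxy)elema-1,3,11(13)-trien-6α,12-olide | C=C[C@]1(C)C[C@H](O[Si](C)(C)C(C)(C)C)[C@H]2C(=C)C(=O)O[C@@H]2[C@H]1C(=C)CO[Si](c1ccccc1)(c1ccccc1)C(C)(C)C | intermediate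
28 | 8α-hydroxy-15-(TBDPS-oxy)elema-1,3,11(13)-trien-6α,12-olide | C=C[C@]1(C)C[C@H](O)[C@H]2C(=C)C(=O)O[C@@H]2[C@H]1C(=C)CO[Si](c1ccccc1)(c1ccccc1)C(C)(C)C | intermediate
29 | (E)-crotonaldehyde | C/C=C/C=O | starting material
30 | (Z)-2-iodobut-2-enal | I/C(=C\C)C=O | intermediate
31 | (Z)-2-iodobut-2-en-1-ol | I/C(=C\C)CO | intermediate
32 | (Z)-1-(TBS-oxy)-2-iodobut-2-ene | I/C(=C\C)CO[Si](C)(C)C(C)(C)C | intermediate
33 | (E)-1-(TBS-oxy)but-2-en-2-yllithium | [Li]/C(=C\C)CO[Si](C)(C)C(C)(C)C | intermediate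
34 | (Z)-2-(TBS-oxymethyl)but-2-enoic acid | O=C(O)/C(=C\C)CO[Si](C)(C)C(C)(C)C | intermediate
35 | mixed anhydride of 34 with 2,4,6-trichlorobenzoic acid | O=C(OC(=O)c1c(Cl)cc(Cl)cc1Cl)/C(=C\C)CO[Si](C)(C)C(C)(C)C | intermediate
36 | 8α-[(Z)-2-(TBS-oxymethyl)but-2-enoyloxy]-15-(TBDPS-oxy)elema-1,3,11(13)-trien-6α,12-olide | C=C[C@]1(C)C[C@H](OC(=O)/C(=C\C)CO[Si](C)(C)C(C)(C)C)[C@H]2C(=C)C(=O)O[C@@H]2[C@H]1C(=C)CO[Si](c1ccccc1)(c1ccccc1)C(C)(C)C | intermediate
37 | CNP0111202.1, 8α-[(Z)-2-(hydroxymethyl)but-2-enoyloxy]-15-hydroxyelema-1,3,11(13)-trien-6α,12-olide | C=C[C@]1(C)C[C@H](OC(=O)/C(=C\C)CO)[C@H]2C(=C)C(=O)O[C@@H]2[C@H]1C(=C)CO | target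

**Step count and risk**

Total step count: 24.
Longest linear sequence: 19 steps (steps 1–3, 5–18, 23 and 24).

The three steps most likely to fail:

Step 13. The carbenoid may approach the α face, because the axial C10 methyl crowds the β face at C6, or it may be used up by the C3=C4 methylene group and by dimerisation, so that the β-C7 adduct forms inefficiently. The fallback makes the C7–C11 bond by enolate alkylation. Enol ether 18 is treated with MeLi in THF at 0 °C, which regenerates lithium enolate 17 regiospecifically, and ethyl iodoacetate is added at −78 °C in THF–DMPU. Alkylation next to the C8 silyl ether may deliver the arm axially and give the C7-epimeric keto ester F1. Because C7 is α to the C6 ketone, brief treatment with DBU in CH2Cl2 should equilibrate it to the all-equatorial keto ester 21, where the route is rejoined.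

Step 15. The electron-transfer reduction may not reach thermodynamic control at C6, or may be slow at the doubly α-branched ketone, and then gives the 6β-alcohol and the cis-lactone. The fallback inverts C6 instead of controlling it. Keto ester 21 is reduced with K[HB(s-Bu)3] in THF at −78 °C, whose hydride enters from the α face opposite the axial C10 methyl, and the 6β-alkoxide closes onto the ester to give the cis-fused 6β,12-lactone F2. Saponification with LiOH in THF–H2O and careful acidification at 0 °C give the 6β-hydroxy acid F3. This is lactonised at once under Mitsunobu conditions (PPh3, DIAD, toluene), the carboxylate displacing the activated C6 oxygen with inversion, to give the trans-lactone 23.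

Step 10. The ketol may lose water to the conjugated enone under amine catalysis, or enamine formation at the hindered ketone may be so slow that aldehyde self-condensation takes over. The fallback accepts the enone and introduces the C8 oxygen afterwards. Keto aldehyde 14 is condensed with piperidine and AcOH in toluene at 50 °C to the cyclohexenone F4. Nucleophilic epoxidation (H2O2, NaOH, MeOH, 0 °C), in which hydroperoxide should add to C8 from the α face away from the axial C10 methyl, gives the 7α,8α-epoxy ketone F5. Reductive cleavage of the C7–O bond with Na[PhSeB(OEt)3] (from PhSeSePh and NaBH4 in EtOH, with AcOH) gives the 8α-hydroxy ketone 15.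

Further compounds
F1 | step 13 | ethyl 2-[(1S,3R,4S,6S)-6-(TBS-oxy)-4-ethenyl-4-methyl-2-oxo-3-[3-(TBDPS-oxy)prop-1-en-2-yl]cyclohexyl]acetate (C7 epimer of 21) | C=C[C@]1(C)C[C@H](O[Si](C)(C)C(C)(C)C)[C@H](CC(=O)OCC)C(=O)[C@H]1C(=C)CO[Si](c1ccccc1)(c1ccccc1)C(C)(C)C
F2 | step 15 | 8α-(TBS-oxy)-15-(TBDPS-oxy)elema-1,3-dien-6β,12-olide (cis-fused lactone, C6 epimer of 23) | C=C[C@]1(C)C[C@H](O[Si](C)(C)C(C)(C)C)[C@H]2CC(=O)O[C@H]2[C@H]1C(=C)CO[Si](c1ccccc1)(c1ccccc1)C(C)(C)C
F3 | step 15 | 6β-hydroxy-8α-(TBS-oxy)-15-(TBDPS-oxy)elema-1,3-dien-12-oic acid | C=C[C@]1(C)C[C@H](O[Si](C)(C)C(C)(C)C)[C@@H](CC(=O)O)[C@@H](O)[C@H]1C(=C)CO[Si](c1ccccc1)(c1ccccc1)C(C)(C)C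
F4 | step 10 | (5S,6R)-5-ethenyl-5-methyl-6-[3-(TBDPS-oxy)prop-1-en-2-yl]cyclohex-2-en-1-one | C=C[C@]1(C)CC=CC(=O)[C@H]1C(=C)CO[Si](c1ccccc1)(c1ccccc1)C(C)(C)C
F5 | step 10 | 7α,8α-epoxide of F4 (epoxy ketone, oxygen on the face opposite the C10 methyl) | C=C[C@]1(C)C[C@@H]2O[C@@H]2C(=O)[C@H]1C(=C)CO[Si](c1ccccc1)(c1ccccc1)C(C)(C)C
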